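**Two curves.** Read as a fraction left, J in Friday's run falls at 0.0788 h⁻¹ between 2.50 h and 5.00 h, then at 0.0703 h⁻¹ up to 10.0 h, while J and E counted together fall at 0.0502 h⁻¹ and then 0.0490 h⁻¹.

| flask | J | remark | time |
|---|---|---|---|
| Friday's | 0.061 M | run made earlier |  |
| Monday's | 0.14 M | run made earlier |  |
| blue | 0.091 M |  | 12 h |
| amber | 0.091 M |  | 20 h |
| green | 0.091 M |  | 25 h |

| run | time / h | E / % | Z / % | J / % | L / % |
|---|---|---|---|---|---|
| Friday's | 2.50 | 10.3 | 3.1 | 80.5 | 6.0 |
| Friday's | 5.00 | 14.0 | 10.0 | 66.1 | 6.6 |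
| Friday's | 8.00 | 15.7 | 17.4 | 53.4 | 8.5 |
| Friday's | 10.0 | 16.2 | 22.4 | 46.5 | 8.3 |
| Monday's | 2.50 | 9.7 | 5.8 | 78.8 | 4.5 |
| Monday's | 5.00 | 14.1 | 15.5 | 62.9 | 4.1 |
| Monday's | 8.00 | 14.5 | 24.8 | 49.7 | 3.9 |
| Monday's | 10.0 | 15.3 | 30.7 | 44.0 | 4.4 |

(readings scatter by 0.5 percentage points)

- percent here means J units held: one Z counts as two
- a reading of L is of its free form alone
- a reading of E is of its free form alone

1. which of these there is most of at the end, counted by the J in it, blue (J / L / E / Z)
2. which of these there is most of at the end, counted by the J in it, amber (J / L / E / Z)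
3. which of these there is most of at the end, counted by the J in it, green (J / L / E / Z)
4. the largest of these amounts at the end, in percent of the J charged, blue
5. the largest of these amounts at the end, in percent of the J charged, amber
6. the largest of these amounts at the end, in percent of the J charged, green

**The stock.** So treat [J]+[E] as one stock. From first to last reading it decays at 0.0494 h⁻¹ on Friday's run and 0.0534 h⁻¹ on Monday's. The charge of 0.091 M lies between those two, so I take their mean, 0.0514 h⁻¹. This is the stock's decay rate, the logarithm of the drop in the fraction left over the time taken, an apparent first-order rate constant. Its halving time is 13.5 h.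

**Blue's curve.** At 10.0 h the stock read 62.7 % on Friday's run and 59.3 % on Monday's, so I start the 0.091 M curve from their mean, 61.0 %. It then falls to 55.0 % at 12 h, reaches half of the charge at 13.9 h, and gives 36.5 % at 20 h and 28.2 % at 25 h.

Z is what remains after the stock, L and the gap in the balance. L ended at 8.3 % on Friday's run and 4.4 % on Monday's, and I take it at their mean, 6.35 %. The gap grew roughly in step with time, to a mean of 6.10 % at 10.0 h. With E near 15.8 %, I reckon blue at J 39.3 % against Z 31.3 %, more J than Z. My Z for amber, 45.0 %, is more than my whole stock for amber, and my Z for green comes to 50.2 %.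

**The forecast.** The forecast, holding that “L stays quasi-steady”, names J at 40 % for blue, Z at 53 % for amber and Z at 62 % for green, the last two above my figures.

**The flask.** Blue ends with J at 40.0 %, amber with Z at 45.8 %, green with Z at 52.4 %. Blue's stock stands at 55.1 % against my 55.0 %. Green's stands at 31.4 % against my 28.2 %, its second half running at 0.0432 h⁻¹, slower than the carried rate.

    J ⇌ E (K = 0.390, k = 0.0580 h⁻¹)
    J → L (k = 0.0300 h⁻¹)
    E → Q (k = 0.0130 h⁻¹)
    L ⇌ Q (K = 1.70, k = 0.00780 h⁻¹)
    J + L → Z (k = 4.50 L mol⁻¹ h⁻¹)
    E ⇌ X (K = 0.350, k = 0.0680 h⁻¹)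

**A richer charge.** Take blue with 0.15 M of J. Monday's charge is nearer to it than Friday's, so its stock and its rate carried from 10.0 h to 12 h give 53.3 %. The stock of that flask stands at 53.4 %, with J at 38.7 %, more than its Z, which stands at 35.5 %.

(The runs come from a simulation with made-up constants.)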